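(The readings come from a simulation with made-up constants, and the scatter is random.)

Each Xp costs one Xa and one Xb, so by that balance [Xb] − [Xa] keeps its charged value through a run. Hold the readings against this.

| setting | north | north-west | south-west | east |
|---|---|---|---|---|
| Xa | 200 mM | 200 mM | 100 mM | 80.0 mM |
| Xb | 220 mM | 330 mM | 220 mM | 100 mM |
| time |  |  |  | 62 h |

| run | time / h | [Xp] / mM |
|---|---|---|
| north run | 2.5 | 59.3 |
| north run | 3.9 | 73.8 |
| north run | 6.2 | 88.3 |
| north run | 9.9 | 101.2 |
| north run | 16 | 112.0 |
| north run | 25 | 120.1 |
| north run | 39 | 124.4 |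
| north run | 62 | 127.4 |
| north-west run | 2.5 | 79.9 |
| north-west run | 3.9 | 96.6 |
| north-west run | 6.2 | 112.4 |
| north-west run | 9.9 | 125.8 |
| north-west run | 16 | 136.7 |
| north-west run | 25 | 144.4 |
| north-west run | 39 | 148.8 |
| north-west run | 62 | 154.0 |
| south-west run | 2.5 | 31.4 |
| south-west run | 3.9 | 41.9 |
| south-west run | 6.2 | 49.9 |
| south-west run | 9.9 | 59.1 |
| south-west run | 16 | 67.1 |
| south-west run | 25 | 71.3 |
| south-west run | 39 | 75.8 |
| south-west run | 62 | 77.9 |

(standard deviation of a reading: 0.6 mM)

- apparent order in [Xa] of the starting rate, round the charge of the north run (the rate where two percent of its Xa have turned into Xp) (one fixed amount of Xp, the same in the runs compared)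
- apparent order in [Xb] of the starting rate, round the charge of the north run (the rate where two percent of its Xa have turned into Xp)
- Xp in the east run at 62 h, as a share of the Xa charged

- Overall: Xa + Xb -> Xp.
- Constant volume, constant temperature.
- An order is taken over about fifteen percent of the charge, up and down.

Watch the north run in slow motion. At 2.5 h, [Xp] already stands at 59.3 mM, which is 29.6% of the Xa charged. Read no tight starting order from that; commit to the east share instead.

Next, take the north run's rise from 2.5 h to 3.9 h: 10.4 mM h⁻¹. At its last reading, the balance leaves [Xa] at 72.6 mM and [Xb] at 92.6 mM. Scale the early rate by [Xa][Xb], and 3.40 mM h⁻¹ is due. The north run's last two readings show 0.130 mM h⁻¹, less than that. So in the north run that balance, with a rate in [Xa][Xb], fails.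

More Xb gives more Xp: the north-west run reaches 154.0 mM against 127.4 mM in the north run. Assume, then, that Xb also leaks away by pairing with itself.

Divide the leak rate by the making rate, and time drops out. This ratio is a selectivity factor. Try a leak 1.50 times the making at equal concentrations. The balance then integrates to one number, the stall number: the square root of charged Xa over Xa not turned into Xp, less one, divided by the Xb-to-Xa charge ratio. That trial puts it at 0.500.

Read it at 62 h in the south-west run, whose Xa charge lies nearer the east charge than the north run's does. The reading gives 0.512. Carried to the east charge, my reckoning gives Xp at 62.8% of the Xa charged at 62 h.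

The forecast says order 0.95 in [Xa], order 0.95 in [Xb] and an east share of 55%, on its reading of “a starting rate close to first order in each of Xa and Xb”.

The flask gives order 1.0 in [Xa], order 1.2 in [Xb] and an east share of 62.1%.

    Xa + Xb → Xp (0.8424 M⁻¹ h⁻¹)
    Xa + 2 Xb → Xp + Xb (0.6912 M⁻² h⁻¹)
    2 Xa → X (0.1037 M⁻¹ h⁻¹)
    2 Xb → Z (0.4140 M⁻¹ h⁻¹)

At the east charge, the two making steps together form Xp at 7.29 mM h⁻¹, while the pairing to Z takes Xb at 8.28 mM h⁻¹, faster than that. At 62 h the east run held Xp at 62.1% of the Xa charged, which makes its stall number 0.499 against 0.512 from the south-west run. Carried to the north run, 0.512 gives 59.1% at 62 h, and the reading there is 63.7%.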